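The runs were generated by integration from invented constants, noise included.

Late in Monday's run, at 4.00 h, I read 50.7% product and 22.2% substrate, so 27.1% of the substrate charged stood as intermediate by difference. To judge how far a flask can go, I balanced the partner, taking one partner for each product.

| setting | Tuesday's | Monday's | Thursday's | flask |
|---|---|---|---|---|
| substrate | 0.30 M | 0.30 M | 0.45 M | 0.30 M |
| partner | 0.33 M (fed, over 20 min) | 0.33 M (fed, over 20 min) | 0.33 M (fed, over 20 min) | 0.330 M (fed, over 20 min) |
| free catalyst | 45 mM | 45 mM | 45 mM | 45 mM |
| second catalyst | 0.15 mM | 0.22 mM | 0.30 mM | 0.30 mM |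
| remark | run made earlier; the fed solution adds 1.0 times the starting volume | run made earlier; the fed solution adds 1.0 times the starting volume | run made earlier; the fed solution adds 1.0 times the starting volume | the fed solution adds 1.0 times the starting volume |
| time |  |  |  | 5.0 h |

| run | time / h | product / % | substrate / % |
|---|---|---|---|
| Tuesday's | 0.333 | 2.2 | 58.7 |
| Tuesday's | 0.500 | 4.9 | 51.8 |
| Tuesday's | 0.833 | 8.6 | 44.0 |
| Tuesday's | 1.33 | 16.0 | 38.0 |
| Tuesday's | 2.50 | 28.9 | 31.2 |
| Tuesday's | 4.00 | 41.4 | 25.9 |
| Monday's | 0.667 | 9.7 | 46.6 |
| Monday's | 1.33 | 21.4 | 36.1 |
| Monday's | 2.00 | 30.7 | 31.4 |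
| Monday's | 2.50 | 37.3 | 28.3 |
| Monday's | 3.00 | 42.5 | 26.4 |
| Monday's | 4.00 | 50.7 | 22.2 |
| Thursday's | 0.333 | 4.9 | 58.7 |
| Thursday's | 1.00 | 19.2 | 40.1 |
| Thursday's | 2.00 | 35.3 | 29.9 |
| Thursday's | 3.00 | 44.6 | 24.9 |
| Thursday's | 4.00 | 51.3 | 21.2 |

(readings scatter by 0.3 percentage points)

- every charge counts on the volume at the start, and the solution that is fed holds the whole dose
- a reading or a percentage of product counts all its forms, free or not
- the concentration of product that is asked is that of its free form alone

- concentration of product (only what is free in solution) at 5.0 h, in M
- concentration of substrate at 5.0 h, in M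
- concentration of intermediate at 5.0 h, in M

The partner cover of the flask came to 110%, meaning the whole charge of partner over the charge of substrate. By that balance, product as a share of the substrate charged stops at the cover where the cover lies below full, and the partner left, as a share of its own charge, is one minus product over cover.

I then turned the settings in turn. By hand, going from Tuesday's second catalyst to Monday's should have raised product 1.47 times, but at 1.33 h the readings gave 1.34 times, less than in proportion. Raising the substrate to Thursday's 0.45 M brought the cover down to 73.3%, making partner the limiting reagent, and Thursday's last reading of 51.3% product put the partner left at 30.0% by my balance. The feed took 20 min, short against the 5.0 h of the flask, so by hand I gave it little weight, though Tuesday's, Monday's and Thursday's runs held it at the same 20 min. In the flask the charge of partner exceeded that of substrate, so my balance put no stop on product short of the whole substrate charged.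

The forecast gave 0.082 M free product, 0.026 M substrate and 0.029 M intermediate, reasoning that “the first step looks reversible”.

The flask gave 0.0890 M free product, 0.0241 M substrate and 0.0296 M intermediate, so the forecast held.

    free catalyst + product ⇌ idle complex, settled at all times (K = 9.80 M⁻¹)
    partner + second catalyst + intermediate → second catalyst + product (k = 440 M⁻² min⁻¹)
    substrate + free catalyst ⇌ free catalyst + intermediate (K = 1.40, k = 2.60 M⁻¹ min⁻¹)
    2 free catalyst ⇌ resting dimer, settled at all times (K = 49.0 M⁻¹)

With 64.2% product at 5.00 h, idle complex counted, the cover of the flask left 41.6% of the partner. The time given kept free product down, since the same flask left until 50.0 h gave 0.137 M free product against 0.0890 M. The neighbour flask with 1.2 M of substrate has a cover of 27.5%, and there partner ran out first, with 27.3% product and 0.762% of the partner left.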